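Ring B of the target (C5–C10) carries oxygen at C6 and methyl groups at C8 and C10 on either side of C9, which is the substitution pattern of 2,6-dimethylbenzoquinone; masked at C6 as a dioxolane, this quinone is an achiral dienone with two homotopic enone arms. The route rests on breaking that symmetry in one operation: a copper-catalysed enantioselective addition of an isopropenyl group to one arm (C4–C5) followed by allylation of the resulting enolate with 2-(phenylsulfonyl)allyl bromide (C1–C10), which sets C5 and C10 and installs the donor and acceptor alkenes for a later radical closure of ring A. The C9 carbonyl and the second enone arm then carry the side chain and the C6/C7 esters.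

Key step: step 5

Remarks on the chemistry:
- Bicyclic compounds are numbered as labdanes (ring A: C1–C5 and C10; ring B: C5–C10; side chain C11–C16). β is the face of the C10 methyl group, α the face of H5. The target is (5S,6S,7S,10S,13E), that is 6β-acetoxy, 7α-isovaleroyloxy.
- The configuration at C2 (sulfone, epimer mixture) and at C9 (carbinol, drawn as the expected 9β-OH) in 12 and 22–26 has no bearing on the target.
- Assumption: phenol 1 is taken as a catalogue compound; otherwise it follows from 2,6-dimethylhydroquinone by methylation of the unhindered hydroxyl.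

Step 1
Reactants: 1 4-methoxy-2,6-dimethylphenol
Product: 2 4,4-dimethoxy-2,6-dimethylcyclohexa-2,5-dien-1-one
Conditions: PhI(OAc)2, MeOH, 0 °C
Reagents that add atoms: methanol, CO
Why: Hypervalent-iodine oxidative dearomatisation of a para-methoxyphenol in methanol places the ketal at the carbon para to the hydroxyl, that is at the unhindered quinone carbonyl, and is far more dependable than acid-catalysed ketalisation of the free quinone.

Step 2
Reactants: 2 4,4-dimethoxy-2,6-dimethylcyclohexa-2,5-dien-1-one; 3 ethane-1,2-diol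
Product: 4 7,9-dimethyl-1,4-dioxaspiro[4.5]deca-6,9-dien-8-one
Conditions: BF3·OEt2 (cat.), DME, 0 °C
Reagents that add atoms: none
Why: Lewis-acid transketalisation of a quinone monoketal is driven by ring formation and gives the compact spiro-dioxolane, the smallest ketal that C6 can carry next to the later C4 gem-dimethyl group and one that survives the organometallic steps.

Step 3
Reactants: 5 phenyl vinyl sulfone; 6 formaldehyde
Product: 7 2-(phenylsulfonyl)prop-2-en-1-ol
Conditions: DABCO, 37% aq. HCHO, THF, rt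
Reagents that add atoms: none
Why: Morita–Baylis–Hillman hydroxymethylation puts the new carbon on the sulfonyl-bearing vinyl carbon, which secures the 2-sulfonyl allyl pattern that bromination and dehydrobromination of allyl phenyl sulfone cannot give (that sequence is expected to end in the 1-sulfonyl isomer).

Step 4
Reactants: 7 2-(phenylsulfonyl)prop-2-en-1-ol
Product: 8 3-bromo-2-(phenylsulfonyl)prop-1-ene
Conditions: PBr3, Et2O, 0 °C
Reagents that add atoms: phosphorus tribromide, BrP(Br)Br
Why: Conversion of an allylic alcohol into the bromide with PBr3, in which direct and allylic (SN2') substitution give the same product because the allyl unit is symmetric.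

Step 5
Reactants: 4 7,9-dimethyl-1,4-dioxaspiro[4.5]deca-6,9-dien-8-one; 9 isopropenylmagnesium bromide; 8 3-bromo-2-(phenylsulfonyl)prop-1-ene
Product: 11 (9S,10S)-7,9-dimethyl-9-[2-(phenylsulfonyl)prop-2-en-1-yl]-10-(prop-1-en-2-yl)-1,4-dioxaspiro[4.5]dec-6-en-8-one, via bromomagnesium enolate 10 (not isolated)
Conditions: CuBr·SMe2 (5 mol %), 1-[2-(diphenylphosphino)ferrocenyl]ethyldicyclohexylphosphine (Josiphos, 6 mol %) of the enantiomeric series that gives (S)-10, 9 (1.2 equiv), t-BuOMe, −78 °C; then 8 (1.5 equiv), DMPU, THF, −78 → −20 °C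
Reagents that add atoms: none
Why: A chiral ferrocenyl-diphosphine complex of monovalent copper takes the isopropenyl group from the Grignard reagent and transfers it to the β-carbon of one enone arm of 4 (π-complexation, oxidative addition, reductive elimination), forming C4–C5 and enolate 10, whose methyl-bearing carbon then attacks the vinyl sulfone terminus of 8 with loss of bromide (addition–elimination), forming C1–C10. The closest known reaction type is the copper-catalysed enantioselective conjugate addition of organomagnesium or organozinc reagents to cyclohexadienones and quinone monoketals with trapping of the enolate by an allylic halide. No ring is closed. C5 is set by the ligand on copper: the two β-carbons of 4 are homotopic and, because the dienone has two mirror planes, only two enantiomeric modes of attack exist, so one catalyst-controlled choice defines the configuration (whichever ligand antipode delivers the drawn enantiomer is used). C10 is set by the substrate, the electrophile approaching the enolate on the face away from the new C5 isopropenyl group, so that the two carbon arms end up trans. The step needs 1,4- over 1,2-addition (secured by copper and by the two methyl groups flanking the carbonyl), mono-addition (the second arm is part of a dienolate until alkylation) and C- over O-alkylation (secured by the soft, highly reactive allylic bromide and DMPU).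

Step 6
Reactants: 11 (9S,10S)-7,9-dimethyl-9-[2-(phenylsulfonyl)prop-2-en-1-yl]-10-(prop-1-en-2-yl)-1,4-dioxaspiro[4.5]dec-6-en-8-one
Product: 12 6,6-ethylenedioxy-2-(phenylsulfonyl)-11-nordrim-7-en-9-one (trans-fused; 5α-H; 10β-CH3)
Conditions: Fe(acac)3 (30 mol %), PhSiH3, EtOH/(CH2OH)2 5:1, 60 °C
Reagents that add atoms: none
Why: Metal-hydride hydrogen-atom-transfer radical cyclisation (reductive olefin coupling): an iron hydride adds a hydrogen atom to the electron-rich isopropenyl group, the tertiary C4 radical adds in a polarity-matched 6-endo mode to the unsubstituted terminus of the vinyl sulfone (C3–C4), and the α-sulfonyl radical is reduced and protonated, the trans ring fusion being dictated by the existing C5 and C10 centres.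

Step 7
Reactants: 13 tert-butyl(but-3-yn-1-yloxy)dimethylsilane; 6 formaldehyde (as paraformaldehyde)
Product: 16 (E)-5-[(tert-butyldimethylsilyl)oxy]-3-methylpent-2-en-1-ol, via alkenyldimethylalane 14 (not isolated), via lithium alkenylalanate 15 (not isolated)
Conditions: AlMe3, Cp2ZrCl2 (25 mol %), CH2Cl2, 0 °C → rt; then n-BuLi, THF, −78 °C; (CH2O)n, −78 °C → rt
Reagents that add atoms: trimethylaluminium, C[Al](C)C
Why: Zirconium-catalysed carboalumination (Negishi) adds methyl and aluminium syn across the terminal alkyne with methyl on the internal carbon, and the derived alanate reacts with formaldehyde with retention, which fixes the E geometry of the future C13–C14 double bond.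

Step 8
Reactants: 16 (E)-5-[(tert-butyldimethylsilyl)oxy]-3-methylpent-2-en-1-ol
Product: 17 (E)-1-[(tert-butyldiphenylsilyl)oxy]-5-[(tert-butyldimethylsilyl)oxy]-3-methylpent-2-ene
Conditions: TBDPSCl, imidazole, DMF, rt
Reagents that add atoms: tert-butyl(chloro)diphenylsilane, CC(C)(C)[Si](Cl)(c1ccccc1)c1ccccc1
Why: Standard silylation of a primary allylic alcohol, the tert-butyldiphenylsilyl ether being chosen to outlast the acidic and oxidative steps ahead.

Step 9
Reactants: 17 (E)-1-[(tert-butyldiphenylsilyl)oxy]-5-[(tert-butyldimethylsilyl)oxy]-3-methylpent-2-ene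
Product: 18 (E)-5-[(tert-butyldiphenylsilyl)oxy]-3-methylpent-3-en-1-ol
Conditions: PPTS, EtOH, 40 °C
Reagents that add atoms: none
Why: Mild acid alcoholysis removes a primary tert-butyldimethylsilyl ether much faster than a tert-butyldiphenylsilyl ether (selective desilylation).

Step 10
Reactants: 18 (E)-5-[(tert-butyldiphenylsilyl)oxy]-3-methylpent-3-en-1-ol
Product: 19 (E)-tert-butyl[(5-iodo-3-methylpent-2-en-1-yl)oxy]diphenylsilane
Conditions: I2, PPh3, imidazole, CH2Cl2, 0 °C
Reagents that add atoms: iodine, II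
Why: Appel-type iodination of a primary alcohol with PPh3 and iodine, which does not touch the trisubstituted alkene or the silyl ether.

Step 11
Reactants: 19 (E)-tert-butyl[(5-iodo-3-methylpent-2-en-1-yl)oxy]diphenylsilane; 12 6,6-ethylenedioxy-2-(phenylsulfonyl)-11-nordrim-7-en-9-one
Product: 22 15-[(tert-butyldiphenylsilyl)oxy]-6,6-ethylenedioxy-2-(phenylsulfonyl)labda-7,13E-dien-9-ol, via alkyllithium 20 (not isolated), via alkylcerium dichloride 21 (not isolated)
Conditions: 19 (2.5 equiv), t-BuLi (2 equiv per iodide), Et2O/pentane, −78 °C; CeCl3, THF, −78 °C; then 12, −78 → −40 °C; aq. NH4Cl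
Reagents that add atoms: none
Why: Iodine–lithium exchange and transmetalation to cerium give a weakly basic nucleophile that adds 1,2 to the hindered, non-enolisable C9 ketone from the α face, anti to the axial C10 methyl (organocerium carbonyl addition); an excess is used because part is consumed by deprotonation next to the sulfone, which is harmless since that carbanion is reprotonated on work-up.

Step 12
Reactants: 22 15-[(tert-butyldiphenylsilyl)oxy]-6,6-ethylenedioxy-2-(phenylsulfonyl)labda-7,13E-dien-9-ol
Product: 23 15-[(tert-butyldiphenylsilyl)oxy]-6,6-ethylenedioxylabda-7,13E-dien-9-ol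
Conditions: 6% Na(Hg), Na2HPO4, MeOH/THF, −20 → 0 °C
Reagents that add atoms: none
Why: Reductive desulfonylation of an alkyl phenyl sulfone by sodium amalgam in buffered methanol, placed here because no reducible carbonyl is present and the tertiary allylic alcohol, ketal and silyl ether are inert.

Step 13
Reactants: 23 15-[(tert-butyldiphenylsilyl)oxy]-6,6-ethylenedioxylabda-7,13E-dien-9-ol
Product: 24 15-[(tert-butyldiphenylsilyl)oxy]-9-hydroxylabda-7,13E-dien-6-one
Conditions: PPTS, acetone/H2O 10:1, 40 °C
Reagents that add atoms: water, O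
Why: The ketal is allylic and strained against the C4 methyl groups, so mild acid hydrolysis releases the conjugated C6 enone while the tertiary alcohol and the silyl ether remain intact (ketal hydrolysis).

Step 14
Reactants: 24 15-[(tert-butyldiphenylsilyl)oxy]-9-hydroxylabda-7,13E-dien-6-one
Product: 25 15-[(tert-butyldiphenylsilyl)oxy]labda-7,13E-diene-6β,9-diol
Conditions: NaBH4, CeCl3·7H2O, MeOH, −78 → −40 °C
Reagents that add atoms: none
Why: Luche reduction gives clean 1,2-reduction of the enone, and hydride is delivered to the α face of C6 because the β face is screened by the axial C10 methyl and the axial C4 methyl, which sets the axial 6β alcohol.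

Step 15
Reactants: 25 15-[(tert-butyldiphenylsilyl)oxy]labda-7,13E-diene-6β,9-diol
Product: 26 6β-acetoxy-15-[(tert-butyldiphenylsilyl)oxy]labda-7,13E-dien-9-ol
Conditions: Ac2O, DMAP, Et3N, CH2Cl2, 40 °C
Reagents that add atoms: acetic anhydride, CC(=O)OC(C)=O
Why: Acetylation under nucleophilic catalysis esterifies the secondary allylic 6β alcohol while the tertiary C9 alcohol stays free.

Step 16
Reactants: 26 6β-acetoxy-15-[(tert-butyldiphenylsilyl)oxy]labda-7,13E-dien-9-ol
Product: 27 6β-acetoxy-15-[(tert-butyldiphenylsilyl)oxy]labda-8,13E-dien-7-one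
Conditions: pyridinium chlorochromate (C5H5NH)[CrO3Cl], NaOAc, 4 Å sieves, CH2Cl2, rt
Reagents that add atoms: pyridinium chlorochromate, [O-][Cr](=O)(=O)Cl.c1cc[nH+]cc1
Why: Babler–Dauben oxidative transposition, in which hexavalent chromium transfers oxygen from the tertiary allylic carbinol position to C7 and oxidises it, moves the double bond to C8–C9 and erases the C9 centre.

Step 17
Reactants: 27 6β-acetoxy-15-[(tert-butyldiphenylsilyl)oxy]labda-8,13E-dien-7-one
Product: 28 6β-acetoxy-15-[(tert-butyldiphenylsilyl)oxy]labda-8,13E-dien-7β-ol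
Conditions: NaBH4, CeCl3·7H2O, MeOH, −78 °C
Reagents that add atoms: none
Why: Luche 1,2-reduction in which hydride approaches C7 anti to the axial C6–O bond (Felkin–Anh) from the α face, where only H5 opposes it, so that the equatorial 7β alcohol should result, which is the epimer opposite to the one the target needs.

Step 18
Reactants: 28 6β-acetoxy-15-[(tert-butyldiphenylsilyl)oxy]labda-8,13E-dien-7β-ol; 29 3-methylbutanoic acid
Product: 30 6β-acetoxy-15-[(tert-butyldiphenylsilyl)oxy]-7α-(3-methylbutanoyloxy)labda-8,13E-diene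
Conditions: PPh3, DIAD, toluene, 0 °C → rt
Reagents that add atoms: none
Why: Mitsunobu esterification replaces the activated 7β hydroxyl by isovalerate with inversion, the carboxylate entering on the α face, while elimination is blocked (no anti-periplanar hydrogen on C6, none at all on C8) and the cis acetate cannot participate.

Step 19
Reactants: 30 6β-acetoxy-15-[(tert-butyldiphenylsilyl)oxy]-7α-(3-methylbutanoyloxy)labda-8,13E-diene
Product: 31 6β-acetoxy-7α-(3-methylbutanoyloxy)labda-8,13E-dien-15-ol
Conditions: HF·pyridine, THF/pyridine, 0 °C → rt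
Reagents that add atoms: none
Why: Fluoride-mediated cleavage of the silyl ether under mildly acidic conditions that leave the acetate, the allylic isovalerate and the alkenes untouched.

Step 20
Reactants: 31 6β-acetoxy-7α-(3-methylbutanoyloxy)labda-8,13E-dien-15-ol
Product: 33 (5S,6S,7S,10S,13E)-6-acetoxy-7-(3-methylbutanoyloxy)labda-8,13-dien-15-oic acid, via enal 32 (not isolated)
Conditions: MnO2, CH2Cl2, rt; filtration; then NaClO2, NaH2PO4, 2-methylbut-2-ene, t-BuOH/H2O, 0 °C → rt
Reagents that add atoms: sodium chlorite, [Na+].[O-]Cl=O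
Why: MnO2 oxidises only the allylic primary alcohol to the E enal, and Pinnick oxidation with a hypochlorite scavenger takes the aldehyde to the acid without touching the esters or the tetrasubstituted alkene.

Compound list
1 | 4-methoxy-2,6-dimethylphenol | COc1cc(C)c(O)c(C)c1 | starting material
2 | 4,4-dimethoxy-2,6-dimethylcyclohexa-2,5-dien-1-one | COC1(OC)C=C(C)C(=O)C(C)=C1 | intermediate
3 | ethane-1,2-diol | OCCO | starting material
4 | 7,9-dimethyl-1,4-dioxaspiro[4.5]deca-6,9-dien-8-one | O=C1C(C)=CC2(OCCO2)C=C1C | intermediate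
5 | phenyl vinyl sulfone | C=CS(=O)(=O)c1ccccc1 | starting material
6 | formaldehyde | C=O | starting material
7 | 2-(phenylsulfonyl)prop-2-en-1-ol | C=C(CO)S(=O)(=O)c1ccccc1 | intermediate
8 | 3-bromo-2-(phenylsulfonyl)prop-1-ene | C=C(CBr)S(=O)(=O)c1ccccc1 | intermediate
9 | isopropenylmagnesium bromide | C=C(C)[Mg]Br | starting material
10 | bromomagnesium (10S)-7,9-dimethyl-10-(prop-1-en-2-yl)-1,4-dioxaspiro[4.5]deca-6,8-dien-8-olate (not isolated) | Br[Mg]OC1=C(C)[C@H](C(C)=C)C2(OCCO2)C=C1C | intermediate
11 | (9S,10S)-7,9-dimethyl-9-[2-(phenylsulfonyl)prop-2-en-1-yl]-10-(prop-1-en-2-yl)-1,4-dioxaspiro[4.5]dec-6-en-8-one (isopropenyl and sulfonylallyl arms trans) | O=C1C(C)=CC2(OCCO2)[C@@H](C(C)=C)[C@]1(C)CC(=C)S(=O)(=O)c1ccccc1 | intermediate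
12 | 6,6-ethylenedioxy-2-(phenylsulfonyl)-11-nordrim-7-en-9-one: trans-decalin with C9 ketone, C7=C8 alkene bearing the C8 methyl, spiro-dioxolane at C6, gem-dimethyl C4, 5α-H, 10β-CH3, C2 epimers | O=C1C(C)=CC2(OCCO2)[C@H]3C(C)(C)CC(S(=O)(=O)c4ccccc4)C[C@]13C | intermediate
13 | tert-butyl(but-3-yn-1-yloxy)dimethylsilane | C#CCCO[Si](C)(C)C(C)(C)C | starting material
14 | (E)-{4-[(tert-butyldimethylsilyl)oxy]-2-methylbut-1-en-1-yl}dimethylalane (not isolated) | C[Al](C)/C=C(\C)CCO[Si](C)(C)C(C)(C)C | intermediate
15 | lithium butyl{(E)-4-[(tert-butyldimethylsilyl)oxy]-2-methylbut-1-en-1-yl}dimethylalanate (not isolated) | [Li+].CCCC[Al-](C)(C)/C=C(\C)CCO[Si](C)(C)C(C)(C)C | intermediate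
16 | (E)-5-[(tert-butyldimethylsilyl)oxy]-3-methylpent-2-en-1-ol | OC/C=C(\C)CCO[Si](C)(C)C(C)(C)C | intermediate
17 | (E)-1-[(tert-butyldiphenylsilyl)oxy]-5-[(tert-butyldimethylsilyl)oxy]-3-methylpent-2-ene | CC(C)(C)[Si](C)(C)OCC/C(C)=C/CO[Si](c1ccccc1)(c1ccccc1)C(C)(C)C | intermediate
18 | (E)-5-[(tert-butyldiphenylsilyl)oxy]-3-methylpent-3-en-1-ol | OCC/C(C)=C/CO[Si](c1ccccc1)(c1ccccc1)C(C)(C)C | intermediate
19 | (E)-tert-butyl[(5-iodo-3-methylpent-2-en-1-yl)oxy]diphenylsilane | ICC/C(C)=C/CO[Si](c1ccccc1)(c1ccccc1)C(C)(C)C | intermediate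
20 | (E)-{5-[(tert-butyldiphenylsilyl)oxy]-3-methylpent-3-en-1-yl}lithium (not isolated) | [Li]CC/C(C)=C/CO[Si](c1ccccc1)(c1ccccc1)C(C)(C)C | intermediate
21 | (E)-{5-[(tert-butyldiphenylsilyl)oxy]-3-methylpent-3-en-1-yl}cerium dichloride (not isolated) | Cl[Ce](Cl)CC/C(C)=C/CO[Si](c1ccccc1)(c1ccccc1)C(C)(C)C | intermediate
22 | 15-[(tert-butyldiphenylsilyl)oxy]-6,6-ethylenedioxy-2-(phenylsulfonyl)labda-7,13E-dien-9-ol (9β-OH, side chain α; 5α-H; 10β-CH3; C2 epimers) | O[C@@]1(CC/C(C)=C/CO[Si](c2ccccc2)(c2ccccc2)C(C)(C)C)C(C)=CC3(OCCO3)[C@H]4C(C)(C)CC(S(=O)(=O)c5ccccc5)C[C@]14C | intermediate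
23 | 15-[(tert-butyldiphenylsilyl)oxy]-6,6-ethylenedioxylabda-7,13E-dien-9-ol (9β-OH) | O[C@@]1(CC/C(C)=C/CO[Si](c2ccccc2)(c2ccccc2)C(C)(C)C)C(C)=CC3(OCCO3)[C@H]4C(C)(C)CCC[C@]14C | intermediate
24 | 15-[(tert-butyldiphenylsilyl)oxy]-9-hydroxylabda-7,13E-dien-6-one (9β-OH) | O[C@@]1(CC/C(C)=C/CO[Si](c2ccccc2)(c2ccccc2)C(C)(C)C)C(C)=CC(=O)[C@H]3C(C)(C)CCC[C@]13C | intermediate
25 | 15-[(tert-butyldiphenylsilyl)oxy]labda-7,13E-diene-6β,9-diol (9β-OH) | O[C@@]1(CC/C(C)=C/CO[Si](c2ccccc2)(c2ccccc2)C(C)(C)C)C(C)=C[C@@H](O)[C@H]3C(C)(C)CCC[C@]13C | intermediate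
26 | 6β-acetoxy-15-[(tert-butyldiphenylsilyl)oxy]labda-7,13E-dien-9-ol (9β-OH) | O[C@@]1(CC/C(C)=C/CO[Si](c2ccccc2)(c2ccccc2)C(C)(C)C)C(C)=C[C@@H](OC(C)=O)[C@H]3C(C)(C)CCC[C@]13C | intermediate
27 | 6β-acetoxy-15-[(tert-butyldiphenylsilyl)oxy]labda-8,13E-dien-7-one | CC(=O)O[C@@H]1C(=O)C(C)=C(CC/C(C)=C/CO[Si](c2ccccc2)(c2ccccc2)C(C)(C)C)[C@@]3(C)CCCC(C)(C)[C@H]13 | intermediate
28 | 6β-acetoxy-15-[(tert-butyldiphenylsilyl)oxy]labda-8,13E-dien-7β-ol | CC(=O)O[C@@H]1[C@H](O)C(C)=C(CC/C(C)=C/CO[Si](c2ccccc2)(c2ccccc2)C(C)(C)C)[C@@]3(C)CCCC(C)(C)[C@H]13 | intermediate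
29 | 3-methylbutanoic acid (isovaleric acid) | CC(C)CC(=O)O | starting material
30 | 6β-acetoxy-15-[(tert-butyldiphenylsilyl)oxy]-7α-(3-methylbutanoyloxy)labda-8,13E-diene | CC(=O)O[C@@H]1[C@@H](OC(=O)CC(C)C)C(C)=C(CC/C(C)=C/CO[Si](c2ccccc2)(c2ccccc2)C(C)(C)C)[C@@]3(C)CCCC(C)(C)[C@H]13 | intermediate
31 | 6β-acetoxy-7α-(3-methylbutanoyloxy)labda-8,13E-dien-15-ol | CC(=O)O[C@@H]1[C@@H](OC(=O)CC(C)C)C(C)=C(CC/C(C)=C/CO)[C@@]2(C)CCCC(C)(C)[C@H]12 | intermediate
32 | 6β-acetoxy-7α-(3-methylbutanoyloxy)labda-8,13E-dien-15-al (not isolated) | CC(=O)O[C@@H]1[C@@H](OC(=O)CC(C)C)C(C)=C(CC/C(C)=C/C=O)[C@@]2(C)CCCC(C)(C)[C@H]12 | intermediate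
33 | (5S,6S,7S,10S,13E)-6-acetoxy-7-(3-methylbutanoyloxy)labda-8,13-dien-15-oic acid (6β-OAc, 7α-ester) | CC(=O)O[C@@H]1[C@@H](OC(=O)CC(C)C)C(C)=C(CC/C(C)=C/C(=O)O)[C@@]2(C)CCCC(C)(C)[C@H]12 | target

Total step count: 20. Longest linear sequence: 14 steps (steps 1, 2, 5, 6 and 11–20; the side-chain branch, steps 7–10 and 11–20, is equally long).

Steps most likely to fail

Step 5. The catalyst may discriminate the enantiotopic faces poorly with an sp2 Grignard reagent at a β-carbon next to the ketal, or the magnesium enolate may be protonated or O-alkylated instead of forming the quaternary carbon. The fallback separates the two bond formations and changes the organometallic class. It sets out from 4: copper-catalysed enantioselective conjugate addition of dimethyl(prop-1-en-2-yl)alane (from isopropenyllithium and Me2AlCl) with Cu(O2CC4H3S) (copper thiophene-2-carboxylate) and a chiral phosphoramidite in Et2O at −30 °C, a reagent class that is known to tolerate α-substituted cyclic enones and cyclohexadienones. The aluminium enolate is trapped with Me3SiCl/Et3N as the isolable trimethylsilyl enol ether [(10S)-7,9-dimethyl-10-(prop-1-en-2-yl)-1,4-dioxaspiro[4.5]deca-6,8-dien-8-yl]oxytrimethylsilane F1. Treatment of F1 with MeLi in THF regenerates the lithium enolate, which is alkylated with 8 in THF/DMPU at −78 °C, anti to the isopropenyl group, and the route is rejoined at 11.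

Step 18. Displacement at the hindered C7 may proceed with retention (acyl transfer to the alcohol instead of SN2), by ionisation with loss of stereochemical integrity, or not at all; the facial outcome of step 17 is a linked uncertainty. The fallback sets the C7 centre by reduction from the β face and is independent of both. It sets out from 27: mild methanolysis of the activated α-acetoxy ketone (catalytic K2CO3, MeOH, −20 °C) should give 15-[(tert-butyldiphenylsilyl)oxy]-6β-hydroxylabda-8,13E-dien-7-one F2. Hydroxyl-directed reduction with Me4NBH(OAc)3 in MeCN/AcOH at −20 °C (Evans–Saksena) delivers hydride intramolecularly from the 6β oxygen to the β face of C7 and should give the trans diol 15-[(tert-butyldiphenylsilyl)oxy]labda-8,13E-diene-6β,7α-diol F3. The less hindered allylic 7α hydroxyl is acylated selectively with isovaleric anhydride and catalytic DMAP in pyridine at 0 °C to give 15-[(tert-butyldiphenylsilyl)oxy]-7α-(3-methylbutanoyloxy)labda-8,13E-dien-6β-ol F4. Forcing acetylation of the axial 6β hydroxyl (Ac2O, DMAP, 40 °C) returns to the route at 30.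

Step 11. The elaborate organometallic may be consumed by deprotonation next to the sulfone or by 1,3-elimination of its allylic silyloxy group before it adds to the congested C9 carbonyl. The fallback adds a cheap, robust nucleophile in large excess and builds the trisubstituted alkene afterwards. It sets out from 12: excess [4-(trimethylsilyl)but-3-yn-1-yl]magnesium bromide with CeCl3 in THF at −78 °C gives 6,6-ethylenedioxy-2-(phenylsulfonyl)-9-[4-(trimethylsilyl)but-3-yn-1-yl]-11-nordrim-7-en-9-ol F5. Desulfonylation with 6% Na(Hg)/Na2HPO4 in MeOH gives 6,6-ethylenedioxy-9-[4-(trimethylsilyl)but-3-yn-1-yl]-11-nordrim-7-en-9-ol F6, and K2CO3/MeOH frees the terminal alkyne 9-(but-3-yn-1-yl)-6,6-ethylenedioxy-11-nordrim-7-en-9-ol F7. Zirconium-catalysed carboalumination (AlMe3, Cp2ZrCl2, −20 °C → rt), then n-BuLi and paraformaldehyde, gives the E allylic alcohol 6,6-ethylenedioxylabda-7,13E-diene-9,15-diol F8. Silylation of the primary hydroxyl (TBDPSCl, imidazole) rejoins the route at 23.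

Further compounds
F1 | step 5 | [(10S)-7,9-dimethyl-10-(prop-1-en-2-yl)-1,4-dioxaspiro[4.5]deca-6,8-dien-8-yl]oxytrimethylsilane | C[Si](C)(C)OC1=C(C)[C@H](C(C)=C)C2(OCCO2)C=C1C
F2 | step 18 | 15-[(tert-butyldiphenylsilyl)oxy]-6β-hydroxylabda-8,13E-dien-7-one | O[C@@H]1C(=O)C(C)=C(CC/C(C)=C/CO[Si](c2ccccc2)(c2ccccc2)C(C)(C)C)[C@@]3(C)CCCC(C)(C)[C@H]13
F3 | step 18 | 15-[(tert-butyldiphenylsilyl)oxy]labda-8,13E-diene-6β,7α-diol | O[C@@H]1[C@@H](O)C(C)=C(CC/C(C)=C/CO[Si](c2ccccc2)(c2ccccc2)C(C)(C)C)[C@@]3(C)CCCC(C)(C)[C@H]13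
F4 | step 18 | 15-[(tert-butyldiphenylsilyl)oxy]-7α-(3-methylbutanoyloxy)labda-8,13E-dien-6β-ol | O[C@@H]1[C@@H](OC(=O)CC(C)C)C(C)=C(CC/C(C)=C/CO[Si](c2ccccc2)(c2ccccc2)C(C)(C)C)[C@@]3(C)CCCC(C)(C)[C@H]13
F5 | step 11 | 6,6-ethylenedioxy-2-(phenylsulfonyl)-9-[4-(trimethylsilyl)but-3-yn-1-yl]-11-nordrim-7-en-9-ol | O[C@@]1(CCC#C[Si](C)(C)C)C(C)=CC2(OCCO2)[C@H]3C(C)(C)CC(S(=O)(=O)c4ccccc4)C[C@]13C
F6 | step 11 | 6,6-ethylenedioxy-9-[4-(trimethylsilyl)but-3-yn-1-yl]-11-nordrim-7-en-9-ol | O[C@@]1(CCC#C[Si](C)(C)C)C(C)=CC2(OCCO2)[C@H]3C(C)(C)CCC[C@]13C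
F7 | step 11 | 9-(but-3-yn-1-yl)-6,6-ethylenedioxy-11-nordrim-7-en-9-ol | O[C@@]1(CCC#C)C(C)=CC2(OCCO2)[C@H]3C(C)(C)CCC[C@]13C
F8 | step 11 | 6,6-ethylenedioxylabda-7,13E-diene-9,15-diol | O[C@@]1(CC/C(C)=C/CO)C(C)=CC2(OCCO2)[C@H]3C(C)(C)CCC[C@]13C
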